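At early times the violet run holds 68.0% of side product after 0.333 d, beside 2.2% of target.

| flask | substrate | partner | remark | time |
|---|---|---|---|---|
| violet | 0.30 M | 1.5 equiv | run made earlier |  |
| grey | 0.15 M | 1.5 equiv | run made earlier |  |
| teal | 0.60 M | 1.5 equiv | run made earlier |  |
| summer | 0.30 M | 1.50 equiv | everything together in a closed stirred flask, run for 2.5 d | 2.5 d |
| autumn | 0.30 M | 1.50 equiv | one stirred flow tank at steady state, fed with the mixture as stated, mean residence time 2.5 d |  |
| dusk | 0.30 M | 1.50 equiv (fed, over 2.00 d) | all but partner at the start; partner goes in evenly over 2.00 d, the run ends at 2.5 d | 2.5 d |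
| dawn | 0.30 M (fed, over 2.00 d) | 1.50 equiv | a stirred flask in which substrate is dosed at a steady rate over 2.00 d without added volume, worked up at 2.5 d | 2.5 d |

| run | time / d | target / % | homo product / % | side product / % |
|---|---|---|---|---|
| violet | 0.333 | 2.2 | 4.8 | 68.0 |
| violet | 0.625 | 2.9 | 4.5 | 84.7 |
| violet | 1.04 | 4.4 | 5.4 | 89.7 |
| violet | 1.25 | 2.8 | 4.5 | 89.8 |
| violet | 1.67 | 4.9 | 4.7 | 89.8 |
| violet | 2.00 | 4.0 | 4.7 | 89.5 |
| violet | 2.50 | 3.8 | 5.1 | 89.8 |
| grey | 0.417 | 1.9 | 2.5 | 79.0 |
| grey | 0.833 | 2.3 | 4.1 | 91.7 |
| grey | 1.25 | 2.5 | 2.9 | 94.1 |
| grey | 1.67 | 1.8 | 1.6 | 93.9 |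
| grey | 2.00 | 2.0 | 2.7 | 93.0 |
| grey | 2.50 | 2.1 | 2.9 | 93.9 |
| grey | 3.00 | 2.1 | 2.4 | 93.7 |
| teal | 0.417 | 3.9 | 9.1 | 72.3 |
| teal | 0.833 | 5.6 | 8.6 | 82.4 |
| teal | 1.25 | 6.0 | 8.8 | 84.8 |
| teal | 1.67 | 5.3 | 7.7 | 84.9 |
| teal | 2.00 | 5.9 | 8.8 | 84.4 |
| teal | 2.50 | 5.8 | 8.7 | 83.7 |
| teal | 3.00 | 5.6 | 8.8 | 83.7 |

(standard deviation of a reading: 0.5 percentage points)

- a species is counted by the substrate in it: one homo product counts as two
- amounts and yields of target count idle adduct too
- the stated concentrations are those of everything mixed, before any reaction; amounts are the same in each set-up
- what was read earlier has a scatter of 0.5 percentage points, one standard deviation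
- steps under discussion: substrate <-> open intermediate; partner -> second intermediate; open intermediate + second intermediate -> target; 2 open intermediate -> homo product; open intermediate -> decomposed reagent; open intermediate -> side product; partner + target <-> idle adduct
- the feed brings no volume worth counting
- the earlier runs were made in a closed, stirred flask

- the set-up with the highest share of target in all that became target or homo product or side product, at the outlet or at the end ("none" if the first two lie within 2 percentage points) (summer / autumn / dusk / dawn / none)
- share of target in all that became target or homo product or side product, at the outlet or at the end, summer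
- share of target in all that became target or homo product or side product, at the outlet or at the end, autumn
- share of target in all that became target or homo product or side product, at the outlet or at the end, dusk
- share of target in all that became target or homo product or side product, at the outlet or at the end, dawn

The fastest rung of the ladder is substrate's own clock. That first violet reading, set against the plateau, gives 4.25 d⁻¹, and the grey run gives 4.44 d⁻¹ at half the charge, so I read a first-order loss with a mean life of 0.235 d.

Target sits on a slower rung. Take the selectivity ratio, target per side product over the late readings, which reads 0.0444 in violet and 0.0224 in grey: twice the ratio at twice the charge, as far as the scatter lets you read it. Teal, at twice violet's charge, reads 0.0679, just 1.53 times violet's ratio, so the proportion does not carry above violet's charge. At violet's charge and below, as my own rough rule, I let c(second intermediate) grow steadily out of partner, and the ratio follow c(partner) times the mean age of the flask when substrate is consumed.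

Summer, like violet, has the age 0.235 d. Dawn, a starved feed, consumes substrate on average at 1.24 d, the middle of the dosing plus the life, so its ratio becomes 0.233. Autumn's contents are older still, 2.5 d, which gives 0.471. In dusk the life is far shorter than the dosing, so partner comes in late and the ratio shrinks to 0.00522.

Ignoring homo product, my shares are 4.25% for summer, 32.0% for autumn, 0.519% for dusk and 18.9% for dawn. They should run high, since this mean counts no second intermediate as used.

The forecast gave 4%, 17.5%, 0.5% and 15% in that order, with autumn ahead: “Autumn leads narrowly.”

The flasks give 3.84%, 18.6%, 0.466% and 15.5%, so autumn leads.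

    substrate ⇌ open intermediate (K = 2.91, k = 0.00433 min⁻¹)
    partner → second intermediate (k = 1.09 × 10⁻⁴ min⁻¹)
    open intermediate + second intermediate → target (k = 0.0341 L mol⁻¹ min⁻¹)
    2 open intermediate → homo product (k = 0.00771 L mol⁻¹ min⁻¹)
    open intermediate → decomposed reagent (k = 1.79 × 10⁻⁴ min⁻¹)
    open intermediate → side product (k = 0.0104 min⁻¹)
    partner + target ⇌ idle adduct, settled at all times (K = 2.50 L mol⁻¹)

My dawn share was high by 3.4 percentage points, my autumn share by 13 points. Dawn's share has nearly come to rest: at ten times the time it reads 15.5%, with 0.59% of substrate left at the end. Summer's share stays at 3.84% and dusk's at 0.466%. In summer, partner falls from 66.8% to 2.10% and c(second intermediate) climbs from 0.133 M to 0.429 M, while open intermediate stands at 0% and target stays at 3.78%.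

A neighbour of dawn with 0.12 M of substrate, equivalents held, scales the ratio with c(partner) to 0.0932, a share of 8.53%. The computed flask gives 8.04%.

(The readings are simulated for substances that don't exist, noise included.)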